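**Plan**
1. Retrosynthesis: all benzyl ethers and the blocking bromines go last. The 4β→8 bond (middle C4–lower C8) and then the 4β→6 bond (upper C4–middle C6) are cut, giving three 3-O-galloylated monomers that all come from tetra-O-benzyl-epicatechin 14.
2. Ring C of 14 is cut at C3–C4 and O1–C8a, giving a 2,4,6-trifluorobenzyl boronate (ring A plus C4) and a trans-2-aryl-oxiranyl anion (O1, C2, C3, ring B).
3. Enabling feature: the vicinal O1–C2/C3–O pattern of ring C lies between benzylic C4 and aryl carbon C8a. An oxirane oxygen can first leave C3 in a boron-to-carbon 1,2-shift and then attack C8a; boron stands in for the C3 oxygen, and the C5/C7 oxygens of ring A are carried as fluorines that make C8a an SNAr site.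
4. Forward: ring C closes on preformed rings A and B (key step), then B→OH and F→OBn. 14 is galloylated directly (lower unit) or after C4 oxidation (upper and middle units). The upper and middle units are joined at middle C6 (C8 blocked by Br), the lower unit is added at its C8, and hydrogenolysis follows.
5. Stereochemistry: C2 comes from a sulfoxide-directed epoxidation, C3 from the stereospecific borylation (retention) and 1,2-shift (inversion), and both C4 centres from attack trans to the 3-oxygen substituent.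

Key step: step 4

Assumption: the (R)-sulfinyl group of 7 is taken to steer the peroxide to the alkene face that gives the (2R,3R)-oxirane 8; if the opposite face is preferred, the (S)-enantiomer of 3 is used and nothing else changes.

**Step 1**
Reactants: 1 2,4,6-trifluorobenzyl bromide
Product: 2 4,4,5,5-tetramethyl-2-(2,4,6-trifluorobenzyl)-1,3,2-dioxaborolane
Conditions: B2pin2, Pd(dba)2 (3 mol%), P(4-MeOC6H4)3 (6 mol%), KOAc, toluene, 50 °C
Reagents that add atoms: bis(pinacolato)diboron (CC1(C)OB(OC1(C)C)B1OC(C)(C)C(C)(C)O1)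
Why: Miyaura borylation of a benzylic bromide (oxidative addition of the C–Br bond, transmetallation with acetate-activated diboron, reductive elimination) should give the benzylboronate, the aryl C–F bonds being inert to the catalyst.

**Step 2**
Reactants: 3 (R)-methyl p-tolyl sulfoxide; 4 diethyl chlorophosphate; 5 3,4-bis(benzyloxy)benzaldehyde
Product: 7 (R,E)-1,2-bis(benzyloxy)-4-[2-(p-tolylsulfinyl)vinyl]benzene, via lithiated phosphonate 6 (not isolated)
Conditions: LiN(iPr)2 (2.1 equiv), THF, −78 °C; 4, −78 → −40 °C; then 5, −78 °C → rt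
Reagents that add atoms: none
Why: One-pot Horner–Wadsworth–Emmons olefination, in which the α-lithiated sulfoxide is phosphorylated and deprotonated again to carbanion 6, whose addition to the aldehyde and loss of phosphate should give the (E)-alkene with the sulfur stereocentre untouched.

**Step 3**
Reactants: 7 (R,E)-vinyl sulfoxide
Product: 8 (2R,3R)-2-[3,4-bis(benzyloxy)phenyl]-3-(p-tolylsulfinyl)oxirane (trans)
Conditions: t-BuOOH (decane), KOtBu (20 mol%), THF, −20 → 0 °C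
Reagents that add atoms: tert-butyl hydroperoxide (CC(C)(C)OO)
Why: Nucleophilic (Weitz–Scheffer type) epoxidation of the vinyl sulfoxide keeps the (E)-geometry as the trans-oxirane, and the sulfinyl stereocentre is expected to direct the peroxide to one alkene face, which sets both oxirane carbons.

**Step 4**
Reactants: 8 (2R,3R)-trans-sulfinyl oxirane; 2 trifluorobenzyl boronate
Product: 12 (2S,3R)-2-[3,4-bis(benzyloxy)phenyl]-5,7-difluoro-3-(4,4,5,5-tetramethyl-1,3,2-dioxaborolan-2-yl)chromane (2,3-cis), via oxiranyllithium 9 (not isolated), via lithium boron ate complex 10 (not isolated), via lithium beta-oxido boronate 11 (not isolated)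
Conditions: t-BuLi (1.05 equiv), THF, −100 °C, 5 min; 2, −100 → 0 °C; then KOtBu, 18-crown-6, DMF, 0 → 25 °C
Reagents that add atoms: none
Why: Proposed new method: sulfoxide–lithium exchange on 8 should give the configurationally stable trans-oxiranyllithium 9, which adds to the boron of 2 with retention (ate complex 10); release of oxirane strain then drives the 1,2-shift of the trifluorobenzyl group from boron to C3, anti to the breaking C3–O bond, which forms C3–C4 and frees O1 as alkoxide 11. This alkoxide closes ring C by 6-exo addition–elimination (SNAr through a Meisenheimer complex) at an ortho C–F carbon, which forms O1–C8a. The closest known reaction types are the homologation of boronic esters with lithiated epoxides (lithiation–borylation, 1,2-metallate rearrangement) and the alkoxide SNAr closure of 2,4,6-trifluorophenyl alcohols to 5,7-difluorochromans; their merger in one flask is the new element. C2 is carried over from the oxirane, and C3 is set by the substrate alone: retention at borylation and inversion in the shift turn the trans-oxirane into the 2,3-cis relationship of boron and aryl. The step needs ring closure to outrun syn-elimination of boron and oxygen (boron-Wittig pathway) from 11, which the fluorine-activated ring, the potassium/crown ether activation and tert-butoxide occupying the free boron site should secure; O3 cannot compete because it is still boron, and the two ortho fluorines are equivalent, so no regiochemical choice arises.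

**Step 5**
Reactants: 12 3-boryl-5,7-difluoroflavan
Product: 13 (2R,3R)-2-[3,4-bis(benzyloxy)phenyl]-5,7-difluorochroman-3-ol
Conditions: H2O2 (30% aq), NaOH, THF, 0 °C
Reagents that add atoms: hydrogen peroxide (OO)
Why: Oxidation of the secondary alkylboronic ester with alkaline peroxide moves C3 from boron to oxygen with retention, so the boron becomes the axial 3-hydroxyl cis to the aryl group; the axial C–B bond is not antiperiplanar to O1–C2, which disfavours β-elimination.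

**Step 6**
Reactants: 13 5,7-difluoroflavan-3-ol
Product: 14 5,7,3',4'-tetra-O-benzyl-(−)-epicatechin
Conditions: BnOH, NaH, NMP, 60 → 120 °C
Reagents that add atoms: benzyl alcohol (OCc1ccccc1)
Why: Twofold nucleophilic aromatic substitution of the ring A fluorides by sodium benzyloxide in a dipolar aprotic solvent installs the C5 and C7 oxygens, and the stereocentres are not touched because C2–H is not acidic while ring B is protected.

**Step 7**
Reactants: 14 tetra-O-benzyl-epicatechin; 15 3,4,5-tris(benzyloxy)benzoic acid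
Product: 16 5,7,3',4'-tetra-O-benzyl-(−)-epicatechin 3-O-[3,4,5-tris(benzyloxy)benzoate]
Conditions: DCC, DMAP, CH2Cl2, rt
Reagents that add atoms: none
Why: Steglich esterification (carbodiimide activation, acyl transfer by DMAP) acylates the single secondary 3-hydroxyl without touching the carbinol stereocentre and gives the nucleophilic lower unit with its gallate already in place.

**Step 8**
Reactants: 14 tetra-O-benzyl-epicatechin
Product: 17 4β-(2-ethoxyethoxy)-5,7,3',4'-tetra-O-benzyl-(−)-epicatechin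
Conditions: DDQ, 2-ethoxyethanol, CH2Cl2, rt
Reagents that add atoms: 2-ethoxyethanol (CCOCCO)
Why: Oxidative benzylic C–H etherification, in which DDQ abstracts hydride from C4 to give a cation stabilised by ring A and the alcohol adds on the face trans to the 3-hydroxyl, should set the 4β-ether.

**Step 9**
Reactants: 17 4β-(2-ethoxyethoxy) ether; 15 3,4,5-tris(benzyloxy)benzoic acid
Product: 18 4β-(2-ethoxyethoxy)-5,7,3',4'-tetra-O-benzyl-(−)-epicatechin 3-O-[3,4,5-tris(benzyloxy)benzoate]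
Conditions: DCC, DMAP, CH2Cl2, rt → 40 °C
Reagents that add atoms: none
Why: Steglich esterification under neutral conditions acylates the one axial 3-hydroxyl next to the acid-labile 4β-ether, so that both electrophilic units carry their gallate before any coupling and no hindered hydroxyl has to be acylated on the trimer.

**Step 10**
Reactants: 18 4β-(2-ethoxyethoxy) gallate
Product: 19 6,8-dibromo-4β-(2-ethoxyethoxy)-5,7,3',4'-tetra-O-benzyl-(−)-epicatechin 3-O-[3,4,5-tris(benzyloxy)benzoate]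
Conditions: NBS (2.1 equiv), CH2Cl2, −40 → 0 °C
Reagents that add atoms: N-bromosuccinimide (O=C1CCC(=O)N1Br)
Why: Electrophilic aromatic bromination goes to the far more electron-rich ring A, first at C8 and then at C6 (the gallate ring is deactivated by its carbonyl), which removes every nucleophilic site of the future upper unit.

**Step 11**
Reactants: 18 4β-(2-ethoxyethoxy) gallate
Product: 20 8-bromo-4β-(2-ethoxyethoxy)-5,7,3',4'-tetra-O-benzyl-(−)-epicatechin 3-O-[3,4,5-tris(benzyloxy)benzoate]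
Conditions: NBS (1.0 equiv), CH2Cl2, −78 °C
Reagents that add atoms: N-bromosuccinimide (O=C1CCC(=O)N1Br)
Why: Electrophilic aromatic bromination with one equivalent at low temperature should go to C8, the most reactive ring A position, leaving C6 as the only nucleophilic site.

**Step 12**
Reactants: 20 8-bromo-4β-(2-ethoxyethoxy) gallate
Product: 21 8-bromo-4β-[(2,6-dimethylphenyl)thio]-5,7,3',4'-tetra-O-benzyl-(−)-epicatechin 3-O-[3,4,5-tris(benzyloxy)benzoate]
Conditions: 2,6-Me2C6H3SH (excess), BF3·OEt2, CH2Cl2, −78 → −20 °C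
Reagents that add atoms: 2,6-dimethylbenzenethiol (Cc1cccc(C)c1S)
Why: Lewis-acid mediated SN1 exchange at C4 (ionisation of the benzylic ether, capture by the thiol trans to the 3-acyloxy group) should give the 4β-thioether, a leaving group that hard Lewis acids leave alone.

**Step 13**
Reactants: 19 6,8-dibromo-4β-(2-ethoxyethoxy) gallate; 21 8-bromo-4β-thioether gallate
Product: 22 [6,8-dibromo-tetra-O-benzyl-epicatechin 3-O-tris(benzyloxy)benzoate]-(4β→6)-[8-bromo-4β-(2,6-dimethylphenylthio)-tetra-O-benzyl-epicatechin 3-O-tris(benzyloxy)benzoate]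
Conditions: TMSOTf (0.2 equiv), CH2Cl2, −78 → −40 °C; 21 (1.5 equiv)
Reagents that add atoms: none
Why: Friedel–Crafts-type interflavan coupling, in which the silyl Lewis acid ionises the 4-alkoxy group of 19 and the C4 cation is attacked by C6 of 21 (its only free ring A position) on the face trans to the 3-acyloxy group, should set the 4β→6 bond while the thioether stays intact.

**Step 14**
Reactants: 22 dimeric 4β-thioether bis-gallate; 16 tetra-O-benzyl-epicatechin 3-O-tris(benzyloxy)benzoate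
Product: 23 [6,8-dibromo-tetra-O-benzyl-epicatechin 3-O-tris(benzyloxy)benzoate]-(4β→6)-[8-bromo-tetra-O-benzyl-epicatechin 3-O-tris(benzyloxy)benzoate]-(4β→8)-[tetra-O-benzyl-epicatechin 3-O-tris(benzyloxy)benzoate]
Conditions: AgOTf, 4 Å MS, CH2Cl2, −40 → 0 °C; 16 (3 equiv)
Reagents that add atoms: none
Why: Thiophilic activation of the benzylic C–S bond by the soft silver salt gives the middle-unit C4 cation, which undergoes Friedel–Crafts attack by C8 of 16 (the most nucleophilic position of a 5,7-dioxygenated flavan) trans to the 3-acyloxy group, setting the 4β→8 bond, while the brominated units offer no competing site.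

**Step 15**
Reactants: 23 protected tribromo trimer trigallate
Product: 24 (−)-epicatechin 3-O-gallate-(4β→6)-(−)-epicatechin 3-O-gallate-(4β→8)-(−)-epicatechin 3-O-gallate
Conditions: H2 (1 atm), Pd(OH)2/C, NaOAc, THF/MeOH/H2O, rt
Reagents that add atoms: none
Why: Hydrogenolysis over Pd(OH)2/C should cleave the twenty-one benzyl ethers and the three aryl C–Br bonds in one operation, the acetate buffer taking up HBr without poisoning the catalyst, while esters and interflavan bonds are stable.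

**Compound list**
1 | 2,4,6-trifluorobenzyl bromide | BrCc1c(F)cc(F)cc1F | starting material
2 | 4,4,5,5-tetramethyl-2-(2,4,6-trifluorobenzyl)-1,3,2-dioxaborolane | CC1(C)OB(Cc2c(F)cc(F)cc2F)OC1(C)C | intermediate
3 | (R)-methyl p-tolyl sulfoxide | Cc1ccc(cc1)[S@](=O)C | starting material
4 | diethyl chlorophosphate | CCOP(=O)(Cl)OCC | starting material
5 | 3,4-bis(benzyloxy)benzaldehyde | O=Cc1ccc(OCc2ccccc2)c(OCc2ccccc2)c1 | starting material
6 | lithium salt of diethyl [(p-tolylsulfinyl)methyl]phosphonate (sulfur as in 3) | [Li+].CCOP(=O)(OCC)[CH-][S@@](=O)c1ccc(C)cc1 | intermediate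
7 | (R,E)-1,2-bis(benzyloxy)-4-[2-(p-tolylsulfinyl)vinyl]benzene | Cc1ccc(cc1)[S@](=O)/C=C/c1ccc(OCc2ccccc2)c(OCc2ccccc2)c1 | intermediate
8 | (2R,3R)-2-[3,4-bis(benzyloxy)phenyl]-3-(p-tolylsulfinyl)oxirane (trans; sulfur geometry as in 7) | Cc1ccc(cc1)[S@](=O)[C@H]1O[C@@H]1c1ccc(OCc2ccccc2)c(OCc2ccccc2)c1 | intermediate
9 | (2R,3R)-3-[3,4-bis(benzyloxy)phenyl]oxiran-2-yllithium (lithium trans to aryl) | [Li][C@H]1O[C@@H]1c1ccc(OCc2ccccc2)c(OCc2ccccc2)c1 | intermediate
10 | lithium pinacolato(oxiranyl)(2,4,6-trifluorobenzyl)borate (boron trans to aryl) | [Li+].CC1(C)O[B-](Cc2c(F)cc(F)cc2F)(OC1(C)C)[C@H]1O[C@@H]1c1ccc(OCc2ccccc2)c(OCc2ccccc2)c1 | intermediate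
11 | lithium (1S,2R)-1-[3,4-bis(benzyloxy)phenyl]-2-(pinacolboryl)-3-(2,4,6-trifluorophenyl)propan-1-olate | [Li+].[O-][C@H](c1ccc(OCc2ccccc2)c(OCc2ccccc2)c1)[C@H](B1OC(C)(C)C(C)(C)O1)Cc1c(F)cc(F)cc1F | intermediate
12 | (2S,3R)-2-[3,4-bis(benzyloxy)phenyl]-5,7-difluoro-3-(pinacolboryl)chromane (2,3-cis) | CC1(C)OB(OC1(C)C)[C@@H]1Cc2c(F)cc(F)cc2O[C@@H]1c1ccc(OCc2ccccc2)c(OCc2ccccc2)c1 | intermediate
13 | (2R,3R)-2-[3,4-bis(benzyloxy)phenyl]-5,7-difluorochroman-3-ol | O[C@@H]1Cc2c(F)cc(F)cc2O[C@@H]1c1ccc(OCc2ccccc2)c(OCc2ccccc2)c1 | intermediate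
14 | 5,7,3',4'-tetra-O-benzyl-(−)-epicatechin, (2R,3R) | O[C@@H]1Cc2c(OCc3ccccc3)cc(OCc3ccccc3)cc2O[C@@H]1c1ccc(OCc2ccccc2)c(OCc2ccccc2)c1 | intermediate
15 | 3,4,5-tris(benzyloxy)benzoic acid | OC(=O)c1cc(OCc2ccccc2)c(OCc2ccccc2)c(OCc2ccccc2)c1 | starting material
16 | 5,7,3',4'-tetra-O-benzyl-(−)-epicatechin 3-O-[3,4,5-tris(benzyloxy)benzoate] | O=C(O[C@@H]1Cc2c(OCc3ccccc3)cc(OCc3ccccc3)cc2O[C@@H]1c1ccc(OCc2ccccc2)c(OCc2ccccc2)c1)c1cc(OCc2ccccc2)c(OCc2ccccc2)c(OCc2ccccc2)c1 | intermediate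
17 | 4β-(2-ethoxyethoxy)-5,7,3',4'-tetra-O-benzyl-(−)-epicatechin (3,4-trans) | O[C@@H]1[C@@H](OCCOCC)c2c(OCc3ccccc3)cc(OCc3ccccc3)cc2O[C@@H]1c1ccc(OCc2ccccc2)c(OCc2ccccc2)c1 | intermediate
18 | 4β-(2-ethoxyethoxy)-5,7,3',4'-tetra-O-benzyl-(−)-epicatechin 3-O-[3,4,5-tris(benzyloxy)benzoate] | O=C(O[C@@H]1[C@@H](OCCOCC)c2c(OCc3ccccc3)cc(OCc3ccccc3)cc2O[C@@H]1c1ccc(OCc2ccccc2)c(OCc2ccccc2)c1)c1cc(OCc2ccccc2)c(OCc2ccccc2)c(OCc2ccccc2)c1 | intermediate
19 | 6,8-dibromo-4β-(2-ethoxyethoxy)-5,7,3',4'-tetra-O-benzyl-(−)-epicatechin 3-O-[3,4,5-tris(benzyloxy)benzoate] | O=C(O[C@@H]1[C@@H](OCCOCC)c2c(OCc3ccccc3)c(Br)c(OCc3ccccc3)c(Br)c2O[C@@H]1c1ccc(OCc2ccccc2)c(OCc2ccccc2)c1)c1cc(OCc2ccccc2)c(OCc2ccccc2)c(OCc2ccccc2)c1 | intermediate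
20 | 8-bromo-4β-(2-ethoxyethoxy)-5,7,3',4'-tetra-O-benzyl-(−)-epicatechin 3-O-[3,4,5-tris(benzyloxy)benzoate] | O=C(O[C@@H]1[C@@H](OCCOCC)c2c(OCc3ccccc3)cc(OCc3ccccc3)c(Br)c2O[C@@H]1c1ccc(OCc2ccccc2)c(OCc2ccccc2)c1)c1cc(OCc2ccccc2)c(OCc2ccccc2)c(OCc2ccccc2)c1 | intermediate
21 | 8-bromo-4β-[(2,6-dimethylphenyl)thio]-5,7,3',4'-tetra-O-benzyl-(−)-epicatechin 3-O-[3,4,5-tris(benzyloxy)benzoate] | O=C(O[C@@H]1[C@@H](Sc3c(C)cccc3C)c2c(OCc3ccccc3)cc(OCc3ccccc3)c(Br)c2O[C@@H]1c1ccc(OCc2ccccc2)c(OCc2ccccc2)c1)c1cc(OCc2ccccc2)c(OCc2ccccc2)c(OCc2ccccc2)c1 | intermediate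
22 | [6,8-dibromo-tetra-O-benzyl-epicatechin 3-O-tris(benzyloxy)benzoate]-(4β→6)-[8-bromo-4β-(2,6-dimethylphenylthio)-tetra-O-benzyl-epicatechin 3-O-tris(benzyloxy)benzoate] | O=C(O[C@@H]1[C@@H](c2c(OCc5ccccc5)c(Br)c3c(c2OCc5ccccc5)[C@H](Sc4c(C)cccc4C)[C@@H](OC(=O)c6cc(OCc7ccccc7)c(OCc7ccccc7)c(OCc7ccccc7)c6)[C@@H](c2ccc(OCc4ccccc4)c(OCc4ccccc4)c2)O3)c2c(OCc3ccccc3)c(Br)c(OCc3ccccc3)c(Br)c2O[C@@H]1c1ccc(OCc2ccccc2)c(OCc2ccccc2)c1)c1cc(OCc2ccccc2)c(OCc2ccccc2)c(OCc2ccccc2)c1 | intermediate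
23 | [6,8-dibromo-tetra-O-benzyl-epicatechin 3-O-tris(benzyloxy)benzoate]-(4β→6)-[8-bromo-tetra-O-benzyl-epicatechin 3-O-tris(benzyloxy)benzoate]-(4β→8)-[tetra-O-benzyl-epicatechin 3-O-tris(benzyloxy)benzoate] | O=C(O[C@@H]1[C@@H](c2c(OCc5ccccc5)c(Br)c3c(c2OCc5ccccc5)[C@H](c2c(OCc5ccccc5)cc(OCc5ccccc5)c4c2O[C@H](c2ccc(OCc5ccccc5)c(OCc5ccccc5)c2)[C@H](OC(=O)c6cc(OCc7ccccc7)c(OCc7ccccc7)c(OCc7ccccc7)c6)C4)[C@@H](OC(=O)c6cc(OCc7ccccc7)c(OCc7ccccc7)c(OCc7ccccc7)c6)[C@@H](c2ccc(OCc4ccccc4)c(OCc4ccccc4)c2)O3)c2c(OCc3ccccc3)c(Br)c(OCc3ccccc3)c(Br)c2O[C@@H]1c1ccc(OCc2ccccc2)c(OCc2ccccc2)c1)c1cc(OCc2ccccc2)c(OCc2ccccc2)c(OCc2ccccc2)c1 | intermediate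
24 | (−)-epicatechin 3-O-gallate-(4β→6)-(−)-epicatechin 3-O-gallate-(4β→8)-(−)-epicatechin 3-O-gallate | O=C(O[C@@H]1[C@@H](c2c(O)cc3c(c2O)[C@H](c2c(O)cc(O)c4c2O[C@H](c2ccc(O)c(O)c2)[C@H](OC(=O)c2cc(O)c(O)c(O)c2)C4)[C@@H](OC(=O)c2cc(O)c(O)c(O)c2)[C@@H](c2ccc(O)c(O)c2)O3)c2c(O)cc(O)cc2O[C@@H]1c1ccc(O)c(O)c1)c1cc(O)c(O)c(O)c1 | target

Total step count: 15. Longest linear sequence: 12 steps (steps 2, 3, 4, 5, 6, 8, 9, 11, 12, 13, 14, 15).

**Steps most likely to fail**

Step 4. What may go wrong: syn-elimination of boron and oxygen from the β-oxido boronate before the ring closes, an incomplete 1,2-shift, or proton transfer from the benzylic boronate to the oxiranyllithium. The fallback uses known chemistry and sets out from 8 and 2. The ate complex 10 is formed as before but treated with Et3SiOTf at −78 °C, the known silyl-triflate-driven variant of the lithiated-epoxide homologation. This gives (1S,2R)-1-[3,4-bis(benzyloxy)phenyl]-1-(triethylsilyloxy)-2-(pinacolboryl)-3-(2,4,6-trifluorophenyl)propane F1, in which no alkoxide is present. NaOH/H2O2 gives the mono-silylated syn-diol (1R,2R)-1-[3,4-bis(benzyloxy)phenyl]-1-(triethylsilyloxy)-3-(2,4,6-trifluorophenyl)propan-2-ol F2. MOMCl/iPr2NEt protects the free hydroxyl (the future C3 oxygen) to give (1R,2R)-1-[3,4-bis(benzyloxy)phenyl]-2-(methoxymethoxy)-1-(triethylsilyloxy)-3-(2,4,6-trifluorophenyl)propane F3. TBAF in THF frees the benzylic alcohol (1R,2R)-1-[3,4-bis(benzyloxy)phenyl]-2-(methoxymethoxy)-3-(2,4,6-trifluorophenyl)propan-1-ol F4. KOtBu in THF/DMF closes ring C by SNAr, with O1 as the only free oxygen, to give (2R,3R)-2-[3,4-bis(benzyloxy)phenyl]-5,7-difluoro-3-(methoxymethoxy)chromane F5. HCl in MeOH removes the acetal and the sequence comes back to the route at 13.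

Step 13. What may go wrong: slow attack at the hindered C6 position between two benzyloxy groups, self-condensation of the electrophile, transfer of the thio group between the two units, or loss of facial control. The fallback builds the chain from the lower end without a thioether and sets out from 20 and 16. TMSOTf coupling of the bromo-capped electrophile 20 with 16 (3 equiv) should give [8-bromo-tetra-O-benzyl-epicatechin 3-O-tris(benzyloxy)benzoate]-(4β→8)-[tetra-O-benzyl-epicatechin 3-O-tris(benzyloxy)benzoate] F6. One equivalent of NBS at −78 °C should brominate C6 of the lower unit, the more electron-rich of the two free ring A positions, to give [8-bromo-tetra-O-benzyl-epicatechin 3-O-tris(benzyloxy)benzoate]-(4β→8)-[6-bromo-tetra-O-benzyl-epicatechin 3-O-tris(benzyloxy)benzoate] F7. TMSOTf coupling of F7 with 19 can then occur only at C6 of the upper unit of F7 and gives the tetrabromo trimer tris-gallate F8. Hydrogenolysis under the conditions of step 15, which also removes the fourth bromine, comes back to the route at 24.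

Step 15. What may go wrong: stalling of the hydrogenolysis part-way through the twenty-one benzyl ethers as bromide builds up on the catalyst, or over-reduction at the benzylic C2–O1 bonds when the reaction is forced. The fallback separates the two tasks and sets out from 23. Homogeneous hydrodebromination with Pd(PPh3)4 and HCO2Na in DMF at 90 °C, which leaves benzyl ethers and esters alone, gives the bromine-free protected trimer tris-gallate F9. Hydrogenolysis of F9 over Pd(OH)2/C in THF/MeOH/H2O, now free of halide, comes back to the route at 24.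

**Further compounds**
F1 | step 4 | (1S,2R)-1-[3,4-bis(benzyloxy)phenyl]-1-(triethylsilyloxy)-2-(pinacolboryl)-3-(2,4,6-trifluorophenyl)propane | CC[Si](CC)(CC)O[C@H](c1ccc(OCc2ccccc2)c(OCc2ccccc2)c1)[C@H](B1OC(C)(C)C(C)(C)O1)Cc1c(F)cc(F)cc1F
F2 | step 4 | (1R,2R)-1-[3,4-bis(benzyloxy)phenyl]-1-(triethylsilyloxy)-3-(2,4,6-trifluorophenyl)propan-2-ol | CC[Si](CC)(CC)O[C@H](c1ccc(OCc2ccccc2)c(OCc2ccccc2)c1)[C@H](O)Cc1c(F)cc(F)cc1F
F3 | step 4 | (1R,2R)-1-[3,4-bis(benzyloxy)phenyl]-2-(methoxymethoxy)-1-(triethylsilyloxy)-3-(2,4,6-trifluorophenyl)propane | CC[Si](CC)(CC)O[C@H](c1ccc(OCc2ccccc2)c(OCc2ccccc2)c1)[C@H](OCOC)Cc1c(F)cc(F)cc1F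
F4 | step 4 | (1R,2R)-1-[3,4-bis(benzyloxy)phenyl]-2-(methoxymethoxy)-3-(2,4,6-trifluorophenyl)propan-1-ol | O[C@H](c1ccc(OCc2ccccc2)c(OCc2ccccc2)c1)[C@H](OCOC)Cc1c(F)cc(F)cc1F
F5 | step 4 | (2R,3R)-2-[3,4-bis(benzyloxy)phenyl]-5,7-difluoro-3-(methoxymethoxy)chromane | COCO[C@@H]1Cc2c(F)cc(F)cc2O[C@@H]1c1ccc(OCc2ccccc2)c(OCc2ccccc2)c1
F6 | step 13 | [8-bromo-tetra-O-benzyl-epicatechin 3-O-tris(benzyloxy)benzoate]-(4β→8)-[tetra-O-benzyl-epicatechin 3-O-tris(benzyloxy)benzoate] | O=C(O[C@@H]1[C@@H](c2c(OCc5ccccc5)cc(OCc5ccccc5)c4c2O[C@H](c2ccc(OCc5ccccc5)c(OCc5ccccc5)c2)[C@H](OC(=O)c6cc(OCc7ccccc7)c(OCc7ccccc7)c(OCc7ccccc7)c6)C4)c2c(OCc3ccccc3)cc(OCc3ccccc3)c(Br)c2O[C@@H]1c1ccc(OCc2ccccc2)c(OCc2ccccc2)c1)c1cc(OCc2ccccc2)c(OCc2ccccc2)c(OCc2ccccc2)c1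
F7 | step 13 | [8-bromo-tetra-O-benzyl-epicatechin 3-O-tris(benzyloxy)benzoate]-(4β→8)-[6-bromo-tetra-O-benzyl-epicatechin 3-O-tris(benzyloxy)benzoate] | O=C(O[C@@H]1[C@@H](c2c(OCc5ccccc5)c(Br)c(OCc5ccccc5)c4c2O[C@H](c2ccc(OCc5ccccc5)c(OCc5ccccc5)c2)[C@H](OC(=O)c6cc(OCc7ccccc7)c(OCc7ccccc7)c(OCc7ccccc7)c6)C4)c2c(OCc3ccccc3)cc(OCc3ccccc3)c(Br)c2O[C@@H]1c1ccc(OCc2ccccc2)c(OCc2ccccc2)c1)c1cc(OCc2ccccc2)c(OCc2ccccc2)c(OCc2ccccc2)c1
F8 | step 13 | [6,8-dibromo-tetra-O-benzyl-epicatechin 3-O-tris(benzyloxy)benzoate]-(4β→6)-[8-bromo-tetra-O-benzyl-epicatechin 3-O-tris(benzyloxy)benzoate]-(4β→8)-[6-bromo-tetra-O-benzyl-epicatechin 3-O-tris(benzyloxy)benzoate] | O=C(O[C@@H]1[C@@H](c2c(OCc5ccccc5)c(Br)c3c(c2OCc5ccccc5)[C@H](c2c(OCc5ccccc5)c(Br)c(OCc5ccccc5)c4c2O[C@H](c2ccc(OCc5ccccc5)c(OCc5ccccc5)c2)[C@H](OC(=O)c6cc(OCc7ccccc7)c(OCc7ccccc7)c(OCc7ccccc7)c6)C4)[C@@H](OC(=O)c6cc(OCc7ccccc7)c(OCc7ccccc7)c(OCc7ccccc7)c6)[C@@H](c2ccc(OCc4ccccc4)c(OCc4ccccc4)c2)O3)c2c(OCc3ccccc3)c(Br)c(OCc3ccccc3)c(Br)c2O[C@@H]1c1ccc(OCc2ccccc2)c(OCc2ccccc2)c1)c1cc(OCc2ccccc2)c(OCc2ccccc2)c(OCc2ccccc2)c1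
F9 | step 15 | [tetra-O-benzyl-epicatechin 3-O-tris(benzyloxy)benzoate]-(4β→6)-[tetra-O-benzyl-epicatechin 3-O-tris(benzyloxy)benzoate]-(4β→8)-[tetra-O-benzyl-epicatechin 3-O-tris(benzyloxy)benzoate] | O=C(O[C@@H]1[C@@H](c2c(OCc5ccccc5)cc3c(c2OCc5ccccc5)[C@H](c2c(OCc5ccccc5)cc(OCc5ccccc5)c4c2O[C@H](c2ccc(OCc5ccccc5)c(OCc5ccccc5)c2)[C@H](OC(=O)c6cc(OCc7ccccc7)c(OCc7ccccc7)c(OCc7ccccc7)c6)C4)[C@@H](OC(=O)c6cc(OCc7ccccc7)c(OCc7ccccc7)c(OCc7ccccc7)c6)[C@@H](c2ccc(OCc4ccccc4)c(OCc4ccccc4)c2)O3)c2c(OCc3ccccc3)cc(OCc3ccccc3)cc2O[C@@H]1c1ccc(OCc2ccccc2)c(OCc2ccccc2)c1)c1cc(OCc2ccccc2)c(OCc2ccccc2)c(OCc2ccccc2)c1
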